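**Retrosynthetic overview**

1. Target ⇐ selective 18-O-acetylation of nargenicin ⇐ Evans–Tishchenko reaction of a 9-hydroxy-11-ketone with pyrrole-2-carbaldehyde (C9 ester and C11 carbinol in one step).
2. Rings A (cyclohexene), B (cyclohexane) and the C8–O–C13 bridge ⇐ one operation: transannular Diels–Alder reaction of an 18-membered macrolide (4E,6E-diene plus C12=C13 silyl enol ether of an 11,13-dione), then opening of a cis-8,9-epoxide by the C13 oxygen; the cycloaddition also contracts the macrocycle to the 10-membered lactone.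
3. Macrolide ⇐ Yamaguchi lactonisation; 11-yn-13-one ⇐ C12 acetylide plus a C13–C19 α-methyl-enoate δ-lactone (from (R)-lactate by crotylboration and ring-closing metathesis, which fixes the 14Z alkene).
4. C1–C12 acid ⇐ Horner–Wadsworth–Emmons union of a C1–C6 allylic phosphonate (Evans glycolate alkylation) with a C7–C12 cis-epoxy aldehyde (Marshall propargylation of (R)-glyceraldehyde acetonide, Payne rearrangement).
5. Ring order: δ-lactone (temporary, opened again) → 18-membered macrolactone → rings A + B + oxa-bridge together.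

Assumption: locants C1–C19 follow nargenicin numbering (C1 lactone carbonyl, C17 lactone carbinol); (R)-glyceraldehyde acetonide is bought.

**Route**

Step 1
Reactants: 1 (2E)-1,4-dibromobut-2-ene
Product: 2 diethyl [(2E)-4-bromobut-2-en-1-yl]phosphonate
Conditions: P(OEt)3 (1 equiv), 1 (3 equiv), neat, 120 °C
Reagents that add atoms: triethyl phosphite, CCOP(OCC)OCC
Why: Michaelis–Arbuzov reaction of one allylic bromide; excess dibromide suppresses the bis-phosphonate and the E alkene is untouched (no stereocentre formed).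

Step 2
Reactants: 3 (4R)-4-benzyl-1,3-oxazolidin-2-one; 4 methoxyacetyl chloride
Product: 5 (4R)-4-benzyl-3-(methoxyacetyl)-1,3-oxazolidin-2-one
Conditions: n-BuLi, THF, −78 °C; then 4, −78 → 0 °C
Reagents that add atoms: none
Why: N-acylation of the lithiated Evans auxiliary by the acid chloride; no new stereocentre.

Step 3
Reactants: 5 (4R)-4-benzyl-3-(methoxyacetyl)-1,3-oxazolidin-2-one; 2 diethyl [(2E)-4-bromobut-2-en-1-yl]phosphonate
Product: 6 (4R)-4-benzyl-3-[(2S,4E)-6-(diethoxyphosphoryl)-2-methoxyhex-4-enoyl]-1,3-oxazolidin-2-one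
Conditions: NaN(SiMe3)2, THF, −78 °C; then 2, −78 → −45 °C
Reagents that add atoms: none
Why: Evans asymmetric glycolate alkylation; the chelated Z-sodium enolate is alkylated by the allylic bromide on the face away from the benzyl group, which sets C2 as S.

Step 4
Reactants: 6 (4R)-4-benzyl-3-[(2S,4E)-6-(diethoxyphosphoryl)-2-methoxyhex-4-enoyl]-1,3-oxazolidin-2-one
Product: 8 (2S,4E)-6-(diethoxyphosphoryl)-2-methoxyhex-4-enoic acid, via peroxy acid 7 (not isolated)
Conditions: LiOH, H2O2, THF/H2O, 0 °C; Na2SO3 (aq); HCl to pH 2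
Reagents that add atoms: hydrogen peroxide, OO
Why: Evans LiOOH cleavage attacks only the exocyclic imide carbonyl, sulfite reduces the peroxy acid, and C2 is not epimerised under these conditions; the phosphonate ester is inert.

Step 5
Reactants: 9 (2S)-but-3-yn-2-ol
Product: 10 (2S)-but-3-yn-2-yl methanesulfonate
Conditions: MsCl, Et3N, CH2Cl2, −78 °C
Reagents that add atoms: methanesulfonyl chloride, CS(=O)(=O)Cl
Why: O-sulfonylation forms the O–S bond only, so the carbinol configuration is retained.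

Step 6
Reactants: 10 (2S)-but-3-yn-2-yl methanesulfonate; 11 (4R)-2,2-dimethyl-1,3-dioxolane-4-carbaldehyde
Product: 13 (1R,2R)-1-[(4R)-2,2-dimethyl-1,3-dioxolan-4-yl]-2-methylbut-3-yn-1-ol, via allenylzinc 12 (not isolated)
Conditions: Pd(OAc)2 (5 mol%), PPh3 (5 mol%), Et2Zn (3 equiv), THF, −78 → −20 °C; NH4Cl (aq)
Reagents that add atoms: none
Why: Marshall propargylation; zerovalent palladium ionises the mesylate with anti-SN2′ inversion, transmetalation gives allenylzinc 12, and its cyclic SE2′ addition sets C10 (R) and C9 (R) anti to each other by reagent control, which here must override the Felkin preference of the aldehyde (mismatched pair, dr about 5:1 expected, minor isomer removed by chromatography).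

Step 7
Reactants: 13 (1R,2R)-1-[(4R)-2,2-dimethyl-1,3-dioxolan-4-yl]-2-methylbut-3-yn-1-ol
Product: 14 (2R,3R,4R)-4-methylhex-5-yne-1,2,3-triol
Conditions: AcOH/H2O (4:1), 23 °C
Reagents that add atoms: none
Why: Acid hydrolysis of the terminal acetonide; no stereocentre is touched.

Step 8
Reactants: 14 (2R,3R,4R)-4-methylhex-5-yne-1,2,3-triol
Product: 17 [(2S,3R)-3-[(2R)-but-3-yn-2-yl]oxiran-2-yl]methanol, via primary tosylate 15 (not isolated), via terminal epoxide 16 (not isolated)
Conditions: NaH (3.2 equiv), N-tosylimidazole (1.05 equiv), THF, 0 → 23 °C; NH4Cl (aq)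
Reagents that add atoms: none
Why: One-pot sulfonylation, Williamson closure and Payne rearrangement; the primary alkoxide is tosylated, O8 closes the terminal epoxide with retention at C8, and the C9 alkoxide opens it at C8 with inversion, so the 8,9-syn triol gives the cis-2,3-epoxy alcohol, whose primary alkoxide is the favoured Payne partner in THF.

Step 9
Reactants: 17 [(2S,3R)-3-[(2R)-but-3-yn-2-yl]oxiran-2-yl]methanol
Product: 18 (2R,3R)-3-[(2R)-but-3-yn-2-yl]oxirane-2-carbaldehyde
Conditions: Dess–Martin periodinane, pyridine, CH2Cl2, 0 → 23 °C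
Reagents that add atoms: none
Why: Dess–Martin oxidation under buffered, non-epimerising conditions; the oxirane C–H is not readily enolised, so the cis-epoxy aldehyde keeps its configuration.

Step 10
Reactants: 8 (2S,4E)-6-(diethoxyphosphoryl)-2-methoxyhex-4-enoic acid; 18 (2R,3R)-3-[(2R)-but-3-yn-2-yl]oxirane-2-carbaldehyde
Product: 19 (2S,4E,6E)-7-[(2S,3R)-3-[(2R)-but-3-yn-2-yl]oxiran-2-yl]-2-methoxyhepta-4,6-dienoic acid
Conditions: 8, LiN(SiMe3)2 (2.1 equiv), THF, −78 °C; then 18, −78 → 0 °C; NH4Cl (aq), pH 4, cold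
Reagents that add atoms: none
Why: Horner–Wadsworth–Emmons olefination; the carboxylate/phosphonate dianion adds through its phosphorus-bearing carbon and phosphate elimination gives the new 6E alkene, while the 4E alkene and the epoxy-aldehyde stereocentres are untouched at low temperature.

Step 11
Reactants: 20 methyl (2R)-2-hydroxypropanoate
Product: 21 methyl (2R)-2-(triethylsilyloxy)propanoate
Conditions: Et3SiCl, imidazole, CH2Cl2, 0 °C
Reagents that add atoms: chlorotriethylsilane, CC[Si](Cl)(CC)CC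
Why: Standard O-silylation; the stereocentre is not involved.

Step 12
Reactants: 21 methyl (2R)-2-(triethylsilyloxy)propanoate
Product: 22 (2R)-2-(triethylsilyloxy)propanal
Conditions: i-Bu2AlH (1.05 equiv), CH2Cl2, −78 °C; aq. potassium sodium tartrate
Reagents that add atoms: none
Why: Partial reduction of the α-silyloxy ester stops at the tetrahedral aluminate at −78 °C, which gives the aldehyde on work-up without epimerisation.

Step 13
Reactants: 22 (2R)-2-(triethylsilyloxy)propanal; 23 2-[(2Z)-but-2-en-1-yl]-4,4,5,5-tetramethyl-1,3,2-dioxaborolane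
Product: 24 (2R,3S,4R)-4-methyl-2-(triethylsilyloxy)hex-5-en-3-ol
Conditions: 23 (1.3 equiv), toluene, 23 °C, 48 h; NaHCO3 (aq)
Reagents that add atoms: none
Why: Substrate-controlled crotylboration through a Zimmerman–Traxler chair; the Z-boronate gives the 16,17-syn relation and Felkin–Anh (Cornforth) attack on the α-silyloxy aldehyde gives the 17,18-anti relation, i.e. 16R,17S.

Step 14
Reactants: 24 (2R,3S,4R)-4-methyl-2-(triethylsilyloxy)hex-5-en-3-ol; 25 2-methylprop-2-enoyl chloride
Product: 26 (2R,3S,4R)-4-methyl-2-(triethylsilyloxy)hex-5-en-3-yl 2-methylprop-2-enoate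
Conditions: 25, Et3N, DMAP (cat.), CH2Cl2, 0 → 23 °C
Reagents that add atoms: none
Why: DMAP-catalysed O-acylation of the secondary alcohol; no stereocentre changes.

Step 15
Reactants: 26 (2R,3S,4R)-4-methyl-2-(triethylsilyloxy)hex-5-en-3-yl 2-methylprop-2-enoate
Product: 27 (5R,6S)-3,5-dimethyl-6-[(1R)-1-(triethylsilyloxy)ethyl]-5,6-dihydro-2H-pyran-2-one
Conditions: second-generation Hoveyda–Grubbs catalyst [(H2IMes)Cl2Ru=CH(2-i-PrOC6H4)] (5 mol%), toluene (5 mM), 80 °C
Reagents that add atoms: none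
Why: Ring-closing metathesis of the methacrylate onto the terminal alkene gives the six-membered unsaturated lactone, in which the C14=C15 alkene can only be Z.

Step 16
Reactants: 19 (2S,4E,6E)-7-[(2S,3R)-3-[(2R)-but-3-yn-2-yl]oxiran-2-yl]-2-methoxyhepta-4,6-dienoic acid; 27 (5R,6S)-3,5-dimethyl-6-[(1R)-1-(triethylsilyloxy)ethyl]-5,6-dihydro-2H-pyran-2-one
Product: 28 C1–C19 seco acid (17-hydroxy-11-yn-13-one)
Conditions: 19, LiN(i-Pr)2 (2.05 equiv), THF, −78 °C; then 27, −78 → −50 °C; NH4Cl (aq) at −78 °C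
Reagents that add atoms: none
Why: The lithium acetylide (formed beside the carboxylate) adds 1,2 to the lactone carbonyl in a ring-opening acylation; the tetrahedral lithium hemiketal survives until the cold quench, so there is no second addition or silyl migration and the Z-enone, C16 and C17 are delivered intact.

Step 17
Reactants: 28 C1–C19 seco acid (17-hydroxy-11-yn-13-one)
Product: 30 18-membered macrolactone ynone, via mixed anhydride 29 (not isolated)
Conditions: 2,4,6-Cl3C6H2COCl, Et3N, THF, 23 °C; then DMAP, toluene (1 mM), 40 °C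
Reagents that add atoms: none
Why: Yamaguchi macrolactonisation at high dilution; the C17 hydroxyl is the only free alcohol and the 18-membered ring is unstrained.

Step 18
Reactants: 30 18-membered macrolactone ynone
Product: 31 macrolide (11Z)-11-(triethylsilyloxy)-11-en-13-one
Conditions: Et3SiOH (1.5 equiv), PMe3 (10 mol%), CH2Cl2, 0 °C
Reagents that add atoms: triethylsilanol, CC[Si](O)(CC)CC
Why: Proposed new method: PMe3 adds to the ynone β-carbon to give a zwitterionic allenolate that deprotonates Et3SiOH, and the silanolate then adds to C11 with anti addition (Z isomer, oxygen cis to the C13 carbonyl), the closest known reaction being the trialkylphosphine-catalysed oxa-Michael addition of alcohols to ynones and alkynoates; no stereocentre is formed.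

Step 19
Reactants: 31 macrolide (11Z)-11-(triethylsilyloxy)-11-en-13-one
Product: 34 11-dehydronodusmicin (9,18-diol 11-ketone), via C13 silyl enol ether 32 (not isolated), via cycloadduct 33 (not isolated)
Conditions: toluene (2 mM), BHT, base-washed glass, 125 °C, 24 h; then CSA (0.3 equiv), MeOH, 0 → 23 °C
Reagents that add atoms: none
Why: Proposed new method: 31 equilibrates by 1,5-silyl shift with 32, whose C12=C13 enol ether (oxygen cis to the C11 ketone) is the dienophile of a 1,7,9-decatrien-3-one, and transannular Diels–Alder reaction through the boat-like transition state with the C11 ketone endo and H8 eclipsing the diene (epoxide oxygen anti to the forming C7–C12 bond) sets C4, C7, C12 and C13 and contracts the ring to the 10-membered lactone, after which acid lets the C13 oxygen open the epoxide at C8 with inversion (5-exo, trans-diaxial) to close the bridge and free O9 while the C18 silyl ether is methanolysed; closure through 31 instead would need a five-membered ring across the cis-epoxide onto the fully substituted C11, and the closest known reactions are intramolecular Diels–Alder reactions of β-alkoxy enones and acid-catalysed epoxide-opening etherifications.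

Step 20
Reactants: 34 11-dehydronodusmicin (9,18-diol 11-ketone); 35 1H-pyrrole-2-carbaldehyde
Product: 36 nargenicin
Conditions: 35 (6 equiv), SmI2 (0.3 equiv), THF, −10 °C
Reagents that add atoms: none
Why: Evans–Tishchenko reaction; the axial C9 hydroxyl forms a samarium-bound hemiacetal with 35 and delivers its hydride intramolecularly to the face of the C11 ketone syn to O9, giving the 9,11-anti diol monoester with the pyrrole-2-carboxylate on O9 and the C11 alcohol in the natural configuration.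

Step 21
Reactants: 36 nargenicin
Product: 37 18-O-acetylnargenicin
Conditions: Ac2O (1.3 equiv), pyridine, CH2Cl2, 0 °C
Reagents that add atoms: acetic anhydride, CC(=O)OC(C)=O
Why: Selective acylation; the side-chain C18 carbinol reacts much faster than the C11 hydroxyl, which is flanked by the C10 methyl group and the ring-fusion carbon C12, and the pyrrole N–H is not acylated without strong base.

**Compound list**

1 | (2E)-1,4-dibromobut-2-ene | BrC/C=C/CBr | starting material
2 | diethyl [(2E)-4-bromobut-2-en-1-yl]phosphonate | CCOP(=O)(C/C=C/CBr)OCC | intermediate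
3 | (4R)-4-benzyl-1,3-oxazolidin-2-one | O=C1N[C@H](Cc2ccccc2)CO1 | starting material
4 | methoxyacetyl chloride | COCC(=O)Cl | starting material
5 | (4R)-4-benzyl-3-(methoxyacetyl)-1,3-oxazolidin-2-one | COCC(=O)N1[C@H](Cc2ccccc2)COC1=O | intermediate
6 | (4R)-4-benzyl-3-[(2S,4E)-6-(diethoxyphosphoryl)-2-methoxyhex-4-enoyl]-1,3-oxazolidin-2-one | CO[C@@H](C/C=C/CP(=O)(OCC)OCC)C(=O)N1[C@H](Cc2ccccc2)COC1=O | intermediate
7 | (2S,4E)-6-(diethoxyphosphoryl)-2-methoxyhex-4-eneperoxoic acid | CO[C@@H](C/C=C/CP(=O)(OCC)OCC)C(=O)OO | intermediate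
8 | (2S,4E)-6-(diethoxyphosphoryl)-2-methoxyhex-4-enoic acid | CO[C@@H](C/C=C/CP(=O)(OCC)OCC)C(=O)O | intermediate
9 | (2S)-but-3-yn-2-ol | C[C@H](O)C#C | starting material
10 | (2S)-but-3-yn-2-yl methanesulfonate | C[C@H](OS(C)(=O)=O)C#C | intermediate
11 | (4R)-2,2-dimethyl-1,3-dioxolane-4-carbaldehyde ((R)-glyceraldehyde acetonide) | CC1(C)OC[C@@H](O1)C=O | starting material
12 | [(Ra)-buta-1,2-dien-1-yl](ethyl)zinc | C[CH]=[C@]=[CH][Zn]CC | intermediate
13 | (1R,2R)-1-[(4R)-2,2-dimethyl-1,3-dioxolan-4-yl]-2-methylbut-3-yn-1-ol | CC1(C)OC[C@@H](O1)[C@H](O)[C@H](C)C#C | intermediate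
14 | (2R,3R,4R)-4-methylhex-5-yne-1,2,3-triol | OC[C@@H](O)[C@H](O)[C@H](C)C#C | intermediate
15 | (2R,3R,4R)-2,3-dihydroxy-4-methylhex-5-yn-1-yl 4-methylbenzenesulfonate | Cc1ccc(cc1)S(=O)(=O)OC[C@@H](O)[C@H](O)[C@H](C)C#C | intermediate
16 | (1R,2R)-2-methyl-1-[(2R)-oxiran-2-yl]but-3-yn-1-ol | C1O[C@H]1[C@H](O)[C@H](C)C#C | intermediate
17 | [(2S,3R)-3-[(2R)-but-3-yn-2-yl]oxiran-2-yl]methanol (cis-epoxide) | OC[C@@H]1O[C@@H]1[C@H](C)C#C | intermediate
18 | (2R,3R)-3-[(2R)-but-3-yn-2-yl]oxirane-2-carbaldehyde (cis-epoxide) | O=C[C@@H]1O[C@@H]1[C@H](C)C#C | intermediate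
19 | (2S,4E,6E)-7-[(2S,3R)-3-[(2R)-but-3-yn-2-yl]oxiran-2-yl]-2-methoxyhepta-4,6-dienoic acid | CO[C@@H](C/C=C/C=C/[C@@H]1O[C@@H]1[C@H](C)C#C)C(=O)O | intermediate
20 | methyl (2R)-2-hydroxypropanoate (methyl (R)-lactate) | C[C@@H](O)C(=O)OC | starting material
21 | methyl (2R)-2-(triethylsilyloxy)propanoate | C[C@@H](O[Si](CC)(CC)CC)C(=O)OC | intermediate
22 | (2R)-2-(triethylsilyloxy)propanal | C[C@@H](O[Si](CC)(CC)CC)C=O | intermediate
23 | 2-[(2Z)-but-2-en-1-yl]-4,4,5,5-tetramethyl-1,3,2-dioxaborolane ((Z)-crotylboronic acid pinacol ester) | C/C=C\CB1OC(C)(C)C(C)(C)O1 | starting material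
24 | (2R,3S,4R)-4-methyl-2-(triethylsilyloxy)hex-5-en-3-ol | C=C[C@@H](C)[C@H](O)[C@@H](C)O[Si](CC)(CC)CC | intermediate
25 | 2-methylprop-2-enoyl chloride (methacryloyl chloride) | CC(=C)C(=O)Cl | starting material
26 | (2R,3S,4R)-4-methyl-2-(triethylsilyloxy)hex-5-en-3-yl 2-methylprop-2-enoate | C=C[C@@H](C)[C@@H]([C@@H](C)O[Si](CC)(CC)CC)OC(=O)C(C)=C | intermediate
27 | (5R,6S)-3,5-dimethyl-6-[(1R)-1-(triethylsilyloxy)ethyl]-5,6-dihydro-2H-pyran-2-one | CC1=C[C@@H](C)[C@@H]([C@@H](C)O[Si](CC)(CC)CC)OC1=O | intermediate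
28 | seco acid: (2S,4E,6E)-7-[(2S,3R)-3-[(2R,6Z,8R,9S,10R)-9-hydroxy-6,8-dimethyl-5-oxo-10-(triethylsilyloxy)undec-6-en-3-yn-2-yl]oxiran-2-yl]-2-methoxyhepta-4,6-dienoic acid (open form of the C13 lactol) | CO[C@@H](C/C=C/C=C/[C@@H]1O[C@@H]1[C@H](C)C#CC(=O)/C(C)=C\[C@@H](C)[C@H](O)[C@@H](C)O[Si](CC)(CC)CC)C(=O)O | intermediate
29 | mixed anhydride of 28 with 2,4,6-trichlorobenzoic acid | CO[C@@H](C/C=C/C=C/[C@@H]1O[C@@H]1[C@H](C)C#CC(=O)/C(C)=C\[C@@H](C)[C@H](O)[C@@H](C)O[Si](CC)(CC)CC)C(=O)OC(=O)c1c(Cl)cc(Cl)cc1Cl | intermediate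
30 | 18-membered macrolactone (C1 to O17): 2S-OMe, 4E,6E-diene, 8S,9R-cis-epoxide, 10R-Me, C11≡C12 alkyne, C13 ketone, 14Z-alkene, 16R-Me, 17S, 18R-OSiEt3 | CO[C@H]1C/C=C/C=C/[C@@H]2O[C@@H]2[C@H](C)C#CC(=O)/C(C)=C\[C@@H](C)[C@@H]([C@@H](C)O[Si](CC)(CC)CC)OC1=O | intermediate
31 | macrolide as 30 but with (11Z)-C11(OSiEt3)=C12H–C13(=O): C11 triethylsilyl enol ether of the 11,13-dione | CO[C@H]1C/C=C/C=C/[C@@H]2O[C@@H]2[C@H](C)/C(O[Si](CC)(CC)CC)=C/C(=O)/C(C)=C\[C@@H](C)[C@@H]([C@@H](C)O[Si](CC)(CC)CC)OC1=O | intermediate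
32 | silatropic isomer of 31: C11 ketone, (12Z)-C12H=C13(OSiEt3) enol ether (oxygen cis to C11) | CO[C@H]1C/C=C/C=C/[C@@H]2O[C@@H]2[C@H](C)C(=O)/C=C(\O[Si](CC)(CC)CC)/C(C)=C\[C@@H](C)[C@@H]([C@@H](C)O[Si](CC)(CC)CC)OC1=O | intermediate
33 | cycloadduct: cis-fused rings A and B with the 10-membered lactone, tertiary 13-OSiEt3, 8,9-epoxide on the face opposite ring A, 11-ketone, 18-OSiEt3 | CO[C@H]1C[C@H]2C=C[C@H]3[C@@H]4O[C@@H]4[C@H](C)C(=O)[C@H]3[C@]2(O[Si](CC)(CC)CC)/C(C)=C\[C@@H](C)[C@@H]([C@@H](C)O[Si](CC)(CC)CC)OC1=O | intermediate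
34 | 11-dehydronodusmicin: nargenicin skeleton with the C8–O–C13 bridge, 9-OH, 11-ketone, 18-OH | CO[C@H]1C[C@H]2C=C[C@H]3[C@H]4O[C@]2(/C(C)=C\[C@@H](C)[C@@H]([C@@H](C)O)OC1=O)[C@@H]3C(=O)[C@@H](C)[C@H]4O | intermediate
35 | 1H-pyrrole-2-carbaldehyde | O=Cc1ccc[nH]1 | starting material
36 | nargenicin (9-O-(1H-pyrrole-2-carbonyl)nodusmicin) | CO[C@H]1C[C@H]2C=C[C@H]3[C@H]4O[C@]2(/C(C)=C\[C@@H](C)[C@@H]([C@@H](C)O)OC1=O)[C@@H]3[C@H](O)[C@@H](C)[C@H]4OC(=O)c1ccc[nH]1 | intermediate
37 | 18-O-acetylnargenicin | CO[C@H]1C[C@H]2C=C[C@H]3[C@H]4O[C@]2(/C(C)=C\[C@@H](C)[C@@H]([C@@H](C)OC(C)=O)OC1=O)[C@@H]3[C@H](O)[C@@H](C)[C@H]4OC(=O)c1ccc[nH]1 | target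

**Step count and risks**

Total: 21 steps. Longest linear sequence: 12 steps (9 → 10 → 13 → 14 → 17 → 18 → 19 → 28 → 30 → 31 → 34 → 36 → 37).

Most likely to fail:

1. Step 19. The vinylogous silyl ester is a deactivated dienophile, and the silatropic pair could also cyclise through 31 (C11=C12 as dienophile, five-membered closure), which would give the wrong skeleton. The fallback takes the oxygen off the dienophile and puts it on C13 after the cycloaddition; it sets out from 31 and comes back at 34. Luche reduction of the C13 ketone of 31 (NaBH4, CeCl3, MeOH, −78 °C) gives the β-silyloxy allylic alcohol F1. Mild acid (PPTS, wet CH2Cl2) triggers the Stork–Danheiser transposition to the (12E,14Z)-dienone macrolide F2, a decatrienone with only one possible dienophile. Heating in toluene gives the transannular cycloadduct F3 with H13 syn to C11. Hydroxylamine (NH2OH·HCl, pyridine) gives the oxime F4. Its iminoxyl radical (PhI(OAc)2, catalytic TEMPO) abstracts the syn, allylic C13–H by 1,5-hydrogen transfer and closes the cis-fused isoxazoline F5. Mo(CO)6 in wet MeCN cleaves the N–O bond to the β-hydroxy ketone F6, and CSA in MeOH then closes the ether bridge and removes the C18 silyl group to give 34.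

2. Step 18. The silanol may not add under phosphine catalysis, or PMe3 may attack the dienyl epoxide. The fallback is stepwise and uncatalysed; it sets out from 30 and comes back at 31. Diethylamine adds to the ynone (THF, 0 °C, aza-Michael) to give the enaminone F7. Hydrolysis on wet silica gel at pH 5–6 gives the enolised 11,13-dione F8. Silylation of the chelated enol with Et3SiCl and imidazole gives 31.

3. Step 20. The axial, hindered C9 hydroxyl and the N–H aldehyde may not enter the samarium-templated hydride transfer. The fallback separates acylation from reduction; it sets out from 34 and comes back at 37. Acetylation of the more exposed C18 hydroxyl (Ac2O, pyridine, 0 °C) gives the 18-acetate F9. Esterification of the C9 hydroxyl with 2-(trichloroacetyl)pyrrole (DMAP, Et3N, MeCN; haloform-type acyl transfer) gives the keto ester F10. Reduction of the C11 ketone with NaBH4 and CeCl3 at −40 °C, hydride arriving from the face opposite the oxa-bridge, gives 37 directly.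

Further compounds

F1 | step 19 | 13-hydroxy analogue of 31 (β-silyloxy allylic alcohol, C13 epimers) | CO[C@H]1C/C=C/C=C/[C@@H]2O[C@@H]2[C@H](C)/C(O[Si](CC)(CC)CC)=C/C(O)/C(C)=C\[C@@H](C)[C@@H]([C@@H](C)O[Si](CC)(CC)CC)OC1=O
F2 | step 19 | (4E,6E,12E,14Z)-dienone macrolide (C11 ketone, C12=C13 unsubstituted) | CO[C@H]1C/C=C/C=C/[C@@H]2O[C@@H]2[C@H](C)C(=O)/C=C/C(C)=C\[C@@H](C)[C@@H]([C@@H](C)O[Si](CC)(CC)CC)OC1=O
F3 | step 19 | transannular cycloadduct with C13–H (13-deoxy analogue of 33) | CO[C@H]1C[C@H]2C=C[C@H]3[C@@H]4O[C@@H]4[C@H](C)C(=O)[C@H]3[C@@H]2/C(C)=C\[C@@H](C)[C@@H]([C@@H](C)O[Si](CC)(CC)CC)OC1=O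
F4 | step 19 | C11 oxime of F3 | CO[C@H]1C[C@H]2C=C[C@H]3[C@@H]4O[C@@H]4[C@H](C)C(=NO)[C@H]3[C@@H]2/C(C)=C\[C@@H](C)[C@@H]([C@@H](C)O[Si](CC)(CC)CC)OC1=O
F5 | step 19 | cis-fused isoxazoline (O on C13, C=N at C11) | CO[C@H]1C[C@H]2C=C[C@H]3[C@@H]4O[C@@H]4[C@H](C)C5=NO[C@@]2([C@@H]35)/C(C)=C\[C@@H](C)[C@@H]([C@@H](C)O[Si](CC)(CC)CC)OC1=O
F6 | step 19 | 13-hydroxy-11-ketone with 8,9-epoxide (desilylated analogue of 33 at O13) | CO[C@H]1C[C@H]2C=C[C@H]3[C@@H]4O[C@@H]4[C@H](C)C(=O)[C@H]3[C@]2(O)/C(C)=C\[C@@H](C)[C@@H]([C@@H](C)O[Si](CC)(CC)CC)OC1=O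
F7 | step 18 | macrolide (11E)-11-(diethylamino)-11-en-13-one (enaminone) | CO[C@H]1C/C=C/C=C/[C@@H]2O[C@@H]2[C@H](C)/C(N(CC)CC)=C\C(=O)/C(C)=C\[C@@H](C)[C@@H]([C@@H](C)O[Si](CC)(CC)CC)OC1=O
F8 | step 18 | macrolide 11,13-dione | CO[C@H]1C/C=C/C=C/[C@@H]2O[C@@H]2[C@H](C)C(=O)CC(=O)/C(C)=C\[C@@H](C)[C@@H]([C@@H](C)O[Si](CC)(CC)CC)OC1=O
F9 | step 20 | 18-O-acetyl-11-dehydronodusmicin | CO[C@H]1C[C@H]2C=C[C@H]3[C@H]4O[C@]2(/C(C)=C\[C@@H](C)[C@@H]([C@@H](C)OC(C)=O)OC1=O)[C@@H]3C(=O)[C@@H](C)[C@H]4O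
F10 | step 20 | 18-O-acetyl-11-dehydronargenicin | CO[C@H]1C[C@H]2C=C[C@H]3[C@H]4O[C@]2(/C(C)=C\[C@@H](C)[C@@H]([C@@H](C)OC(C)=O)OC1=O)[C@@H]3C(=O)[C@@H](C)[C@H]4OC(=O)c1ccc[nH]1
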